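The hexasubstituted central benzene ring (C1 bears OMe, C3 bears OH) is built last instead of being substituted as a preformed arene. A Danheiser benzannulation joins a 2,3,4-trisubstituted cyclobutenone (supplying C3 to C6 with the C4 and C6 benzyl groups and the C5 phenethyl chain) to a 1-methoxyalkyne (supplying C1 and C2), forming C3–C2, C1–C6 and C3–C4 in one operation. The step exploits the resorcinol monomethyl ether pattern of that ring: the meta-related C3–OH and C1–OMe emerge already differentiated and all six substituents arrive in place. The cyclobutenone is made from the same ynol ether by ketene cycloaddition, Grignard addition and carbonyl transposition; the four outer phenols travel as benzyl ethers.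

Key step: step 7

Remarks on the chemistry: the central ring is numbered C1 (OMe), C2, C3 (OH), C4, C5 (phenethyl), C6, with 4-hydroxybenzyl groups on C2, C4 and C6. The target is achiral. Apart from OH versus OMe, its central ring is symmetric about the C2–C5 axis. Compounds 8, 13, 14, 16 and 18 are racemic or diastereomeric mixtures whose stereocenters disappear on aromatization. LiNEt2 is taken as a preformed reagent.

Step 1
Reactants: 1 chloroacetaldehyde dimethyl acetal; 2 4-(benzyloxy)benzyl chloride
Product: 4 1-(benzyloxy)-4-(3-methoxyprop-2-yn-1-yl)benzene, via lithium methoxyacetylide 3 (not isolated)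
Conditions: LiNEt2 (3.0 equiv), THF, 0 °C; then 2, Bu4NI (cat.), DMPU, −78 °C to rt
Reagents that add atoms: none
Why: Three equivalents of amide base bring about two β-eliminations (loss of methanol, then of HCl) and deprotonation of the methoxyacetylene so formed, and acetylide 3 should then be C-alkylated by the activated benzylic chloride in an SN2 reaction that DMPU and iodide catalysis accelerate (one-pot alkoxyacetylide generation and alkylation).

Step 2
Reactants: 5 3-[4-(benzyloxy)phenyl]propanoic acid
Product: 6 3-[4-(benzyloxy)phenyl]propanoyl chloride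
Conditions: (COCl)2, DMF (cat.), CH2Cl2, 0 °C to rt; used crude
Reagents that add atoms: oxalyl chloride, O=C(Cl)C(=O)Cl
Why: Vilsmeier-type activation by catalytic DMF converts the acid into its chloride under mild conditions that leave the aryl benzyl ether untouched (acid chloride formation with oxalyl chloride).

Step 3
Reactants: 6 3-[4-(benzyloxy)phenyl]propanoyl chloride; 4 1-(benzyloxy)-4-(3-methoxyprop-2-yn-1-yl)benzene
Product: 8 2,4-bis[4-(benzyloxy)benzyl]-3-methoxycyclobut-2-en-1-one (racemic), via ketene 7 (not isolated)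
Conditions: 6 (1.5 equiv), Et3N (1.6 equiv, slow addition), CH2Cl2, rt to 40 °C
Reagents that add atoms: none
Why: Slow dehydrochlorination keeps the concentration of aldoketene 7 low so that its [2+2] cycloaddition with the electron-rich ynol ether outruns dimerization, the nucleophilic benzyl-bearing alkyne carbon bonding to the ketene carbonyl carbon to give the 3-methoxycyclobutenone; the new C4 stereocenter forms without control and is racemic (ketene–alkoxyalkyne [2+2] cycloaddition).

Step 4
Reactants: 9 2-(3-hydroxyphenyl)ethanol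
Product: 10 2-[3-(benzyloxy)phenyl]ethanol
Conditions: BnBr (1.05 equiv), K2CO3, acetone, reflux
Reagents that add atoms: benzyl bromide, BrCc1ccccc1
Why: Carbonate deprotonates only the phenol, so Williamson etherification with benzyl bromide is selective for the phenolic oxygen over the primary alcohol.

Step 5
Reactants: 10 2-[3-(benzyloxy)phenyl]ethanol
Product: 11 1-(benzyloxy)-3-(2-bromoethyl)benzene
Conditions: CBr4, PPh3, CH2Cl2, 0 °C to rt
Reagents that add atoms: carbon tetrabromide, BrC(Br)(Br)Br
Why: The Appel reaction converts the primary alcohol into the bromide by SN2 displacement of an alkoxyphosphonium ion under neutral conditions that spare the benzyl ether.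

Step 6
Reactants: 11 1-(benzyloxy)-3-(2-bromoethyl)benzene; 8 2,4-bis[4-(benzyloxy)benzyl]-3-methoxycyclobut-2-en-1-one
Product: 14 2,4-bis[4-(benzyloxy)benzyl]-3-{2-[3-(benzyloxy)phenyl]ethyl}cyclobut-2-en-1-one (racemic), via Grignard reagent 12 (not isolated), via carbinol 13 (not isolated)
Conditions: 11, Mg turnings, I2 (cat.), THF, rt; then 8, THF, −78 to 0 °C; then 1 M aq. HCl, rt
Reagents that add atoms: water, O
Why: The Grignard reagent adds 1,2 to the carbonyl of the vinylogous ester (enolization is disfavored because the enolate would be a cyclobutadiene), and dilute acid then ionizes the tertiary allylic alcohol of 13 with help from the methoxy group, water adds at the oxocarbenium carbon and methanol is lost, which transposes the carbonyl (organometallic addition to a 3-alkoxycyclobutenone followed by acidic hydrolysis); the stereocenters of 13 are uncontrolled and irrelevant, the C4 stereocenter of 14 is racemic, and since both ring CH carbons of 13 carry the same benzyl group either sense of dehydration gives the same constitution.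

Step 7
Reactants: 14 2,4-bis[4-(benzyloxy)benzyl]-3-{2-[3-(benzyloxy)phenyl]ethyl}cyclobut-2-en-1-one; 4 1-(benzyloxy)-4-(3-methoxyprop-2-yn-1-yl)benzene
Product: 19 2,4,6-tris[4-(benzyloxy)benzyl]-3-{2-[3-(benzyloxy)phenyl]ethyl}-5-methoxyphenol, via vinylketene 15 (not isolated), via vinylcyclobutenone 16 (not isolated), via dienylketene 17 (not isolated), via cyclohexadienone 18 (not isolated)
Conditions: 4 (1.5 equiv), toluene, sealed tube, 80 °C then 120 °C
Reagents that add atoms: none
Why: Heating opens 14 by a conrotatory 4π electrocyclic cleavage of its C(=O)–C(sp3) bond to vinylketene 15, whose ketene C=C undergoes a [2+2] cycloaddition with ynol ether 4 to give 16 (forming C3–C2 and C1–C6); a second 4π opening gives dienylketene 17, disrotatory 6π electrocyclization forms C3–C4 to give 18, and enolization delivers phenol 19. The closest known reaction type is the Danheiser benzannulation of cyclobutenones with 1-alkoxyalkynes to resorcinol monoethers, applied here at the crowded, hexasubstituted end of its scope. The transient four-membered ring closes by a thermal ketene–alkyne [2+2] cycloaddition and the central six-membered ring closes by 6π electrocyclization of the dienylketene, after which tautomerization makes it aromatic. No stereocenter is created in 19: the racemic stereocenter of 14 becomes sp2 on ring opening and the one in 18 is erased on enolization. The regiochemistry needed (benzyl-bearing alkyne carbon to the ketene carbonyl carbon, so that OMe ends meta to OH) is secured by the polarization of the ynol ether, whose β-carbon is the nucleophile toward the electrophilic ketene carbon, and the geometry needed is secured by outward rotation of the C4 benzyl group, which gives the E-vinylketene with hydrogen inside and so disfavors a 1,5-hydrogen shift. A methyl ynol ether is chosen because, having no β-hydrogen on its O-alkyl group, it cannot fragment to a ketene and an alkene at the reaction temperature.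

Step 8
Reactants: 19 2,4,6-tris[4-(benzyloxy)benzyl]-3-{2-[3-(benzyloxy)phenyl]ethyl}-5-methoxyphenol
Product: 20 2,4,6-tris(4-hydroxybenzyl)-3-[2-(3-hydroxyphenyl)ethyl]-5-methoxyphenol (CNP0262401.0)
Conditions: H2 (1 atm), 10% Pd/C, EtOAc–MeOH, rt
Reagents that add atoms: none
Why: The four aryl benzyl ethers should be cleaved by palladium-catalysed hydrogenolysis, while the aryl methyl ether, the diarylmethane C–C bonds and the arenes are inert under these mild conditions.

Compound list
1 | chloroacetaldehyde dimethyl acetal | COC(CCl)OC | starting material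
2 | 4-(benzyloxy)benzyl chloride | ClCc1ccc(OCc2ccccc2)cc1 | starting material
3 | lithium methoxyacetylide | [Li]C#COC | intermediate (not isolated)
4 | 1-(benzyloxy)-4-(3-methoxyprop-2-yn-1-yl)benzene (methyl ynol ether, used in steps 3 and 7) | COC#CCc1ccc(OCc2ccccc2)cc1 | intermediate
5 | 3-[4-(benzyloxy)phenyl]propanoic acid | O=C(O)CCc1ccc(OCc2ccccc2)cc1 | starting material
6 | 3-[4-(benzyloxy)phenyl]propanoyl chloride | O=C(Cl)CCc1ccc(OCc2ccccc2)cc1 | intermediate
7 | [4-(benzyloxy)benzyl]ketene (3-[4-(benzyloxy)phenyl]prop-1-en-1-one) | O=C=CCc1ccc(OCc2ccccc2)cc1 | intermediate (not isolated)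
8 | 2,4-bis[4-(benzyloxy)benzyl]-3-methoxycyclobut-2-en-1-one (racemic) | COC1=C(Cc2ccc(OCc3ccccc3)cc2)C(=O)C1Cc1ccc(OCc2ccccc2)cc1 | intermediate
9 | 2-(3-hydroxyphenyl)ethanol | OCCc1cccc(O)c1 | starting material
10 | 2-[3-(benzyloxy)phenyl]ethanol | OCCc1cccc(OCc2ccccc2)c1 | intermediate
11 | 1-(benzyloxy)-3-(2-bromoethyl)benzene | BrCCc1cccc(OCc2ccccc2)c1 | intermediate
12 | {2-[3-(benzyloxy)phenyl]ethyl}magnesium bromide | Br[Mg]CCc1cccc(OCc2ccccc2)c1 | intermediate (not isolated)
13 | 2,4-bis[4-(benzyloxy)benzyl]-1-{2-[3-(benzyloxy)phenyl]ethyl}-3-methoxycyclobut-2-en-1-ol (mixture of diastereomers, racemic) | COC1=C(Cc2ccc(OCc3ccccc3)cc2)C(O)(CCc2cccc(OCc3ccccc3)c2)C1Cc1ccc(OCc2ccccc2)cc1 | intermediate (not isolated)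
14 | 2,4-bis[4-(benzyloxy)benzyl]-3-{2-[3-(benzyloxy)phenyl]ethyl}cyclobut-2-en-1-one (racemic) | O=C1C(Cc2ccc(OCc3ccccc3)cc2)=C(CCc2cccc(OCc3ccccc3)c2)C1Cc1ccc(OCc2ccccc2)cc1 | intermediate
15 | (3E)-2-[4-(benzyloxy)benzyl]-3-{2-[3-(benzyloxy)phenyl]ethyl}-5-[4-(benzyloxy)phenyl]penta-1,3-dien-1-one (vinylketene, hydrogen cis to the ketene arm) | O=C=C(Cc1ccc(OCc2ccccc2)cc1)/C(CCc1cccc(OCc2ccccc2)c1)=C/Cc1ccc(OCc2ccccc2)cc1 | intermediate (not isolated)
16 | 2,4-bis[4-(benzyloxy)benzyl]-3-methoxy-4-{(E)-1-[4-(benzyloxy)phenyl]-5-[3-(benzyloxy)phenyl]pent-2-en-3-yl}cyclobut-2-en-1-one (racemic) | COC1=C(Cc2ccc(OCc3ccccc3)cc2)C(=O)C1(Cc1ccc(OCc2ccccc2)cc1)/C(CCc1cccc(OCc2ccccc2)c1)=C/Cc1ccc(OCc2ccccc2)cc1 | intermediate (not isolated)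
17 | (3E,5E)-2,4-bis[4-(benzyloxy)benzyl]-5-{2-[3-(benzyloxy)phenyl]ethyl}-7-[4-(benzyloxy)phenyl]-3-methoxyhepta-1,3,5-trien-1-one (dienylketene, ketene arm cis to C5 across C3=C4) | O=C=C(Cc1ccc(OCc2ccccc2)cc1)/C(OC)=C(Cc1ccc(OCc2ccccc2)cc1)\C(CCc1cccc(OCc2ccccc2)c1)=C\Cc1ccc(OCc2ccccc2)cc1 | intermediate (not isolated)
18 | 2,4,6-tris[4-(benzyloxy)benzyl]-5-{2-[3-(benzyloxy)phenyl]ethyl}-3-methoxycyclohexa-2,4-dien-1-one (racemic) | COC1=C(Cc2ccc(OCc3ccccc3)cc2)C(=O)C(Cc2ccc(OCc3ccccc3)cc2)C(CCc2cccc(OCc3ccccc3)c2)=C1Cc1ccc(OCc2ccccc2)cc1 | intermediate (not isolated)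
19 | 2,4,6-tris[4-(benzyloxy)benzyl]-3-{2-[3-(benzyloxy)phenyl]ethyl}-5-methoxyphenol (tetra-O-benzyl target) | COc1c(Cc2ccc(OCc3ccccc3)cc2)c(O)c(Cc2ccc(OCc3ccccc3)cc2)c(CCc2cccc(OCc3ccccc3)c2)c1Cc1ccc(OCc2ccccc2)cc1 | intermediate
20 | 2,4,6-tris(4-hydroxybenzyl)-3-[2-(3-hydroxyphenyl)ethyl]-5-methoxyphenol (CNP0262401.0) | COc1c(Cc2ccc(O)cc2)c(O)c(Cc2ccc(O)cc2)c(CCc2cccc(O)c2)c1Cc1ccc(O)cc1 | target

Total step count: 8. Longest linear sequence: 5 steps (for example steps 1, 3, 6, 7, 8).

Steps most likely to fail

Step 7. The cycloaddition of the crowded, α-benzyl-substituted vinylketene with the ynol ether may be slow. O-acylation of the product phenol by the vinylketene, ketene oligomerization, or inward rotation followed by a 1,5-hydrogen shift could then compete. Any aryl ester from O-acylation would be cleaved with KOH in MeOH before purification. The fallback sets out from cyclobutenone 14 and returns at 19. It replaces the methyl ynol ether by a more nucleophilic silyl ynol ether and introduces the O-methyl group afterwards. Commercial ethyl 2-[4-(benzyloxy)phenyl]acetate would be taken through the rearrangement stage of a Kowalski ester homologation (CH2Br2, lithium 2,2,6,6-tetramethylpiperidide, THF, −78 °C; then n-BuLi with warming) to lithium 3-[4-(benzyloxy)phenyl]prop-1-yn-1-olate F1. O-Silylation with TIPSCl should give {[3-(4-benzyloxyphenyl)prop-1-yn-1-yl]oxy}triisopropylsilane F2. Heating 14 with F2 in toluene should give, by the same pericyclic cascade, 2,4,6-tris[4-(benzyloxy)benzyl]-3-{2-[3-(benzyloxy)phenyl]ethyl}-5-[(triisopropylsilyl)oxy]phenol F3. Methylation of its free hydroxyl (NaH, MeI, THF) would give triisopropyl{2,4,6-tris[4-(benzyloxy)benzyl]-3-{2-[3-(benzyloxy)phenyl]ethyl}-5-methoxyphenoxy}silane F4, and TBAF in THF would then free the other oxygen. Because the central ring is symmetric about its C2–C5 axis apart from OH versus OMe, the phenol obtained is 19 itself.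

Step 1. The liberated diethylamine may be N-benzylated, the product may isomerize from propargyl to allenyl ether under the basic conditions, or the SN2 alkylation of the acetylide may be sluggish. The fallback sets out from 1 and 2 and returns at 4, replacing the alkylation by a cross-coupling under neutral conditions. Acetylide 3, generated from 1 as before, would be quenched with Bu3SnCl to give tributyl(methoxyethynyl)stannane F5, which is distilled free of amine and base. A Stille coupling of F5 with benzylic chloride 2 (Pd(PPh3)4 (cat.), THF, 65 °C) should then give 4.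

Step 3. The aldoketene may dimerize faster than it is trapped, and the acid-sensitive ynol ether may be hydrated in the presence of the ammonium salt. The fallback sets out from 2 and returns at 14, generating the same ketene thermally without amine or acid chloride. Commercial ethoxyacetylene would be deprotonated with n-BuLi (THF, −78 °C) to lithium ethoxyacetylide F6 and alkylated with 2 (DMPU, Bu4NI (cat.)) to 1-(benzyloxy)-4-(3-ethoxyprop-2-yn-1-yl)benzene F7. Heating F7 in toluene at about 120 °C should expel ethylene by a retro-ene reaction to give ketene 7, which is captured in the flask by unchanged F7 to give 2,4-bis[4-(benzyloxy)benzyl]-3-ethoxycyclobut-2-en-1-one F8. Treating F8 with Grignard reagent 12 and then dilute HCl, as in step 6, should pass through 2,4-bis[4-(benzyloxy)benzyl]-1-{2-[3-(benzyloxy)phenyl]ethyl}-3-ethoxycyclobut-2-en-1-ol F9 and give 14 with loss of ethanol.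

Further compounds
F1 | step 7 | lithium 3-[4-(benzyloxy)phenyl]prop-1-yn-1-olate | [Li]OC#CCc1ccc(OCc2ccccc2)cc1
F2 | step 7 | {[3-(4-benzyloxyphenyl)prop-1-yn-1-yl]oxy}triisopropylsilane | CC(C)[Si](OC#CCc1ccc(OCc2ccccc2)cc1)(C(C)C)C(C)C
F3 | step 7 | 2,4,6-tris[4-(benzyloxy)benzyl]-3-{2-[3-(benzyloxy)phenyl]ethyl}-5-[(triisopropylsilyl)oxy]phenol | CC(C)[Si](Oc1c(Cc2ccc(OCc3ccccc3)cc2)c(O)c(Cc2ccc(OCc3ccccc3)cc2)c(CCc2cccc(OCc3ccccc3)c2)c1Cc1ccc(OCc2ccccc2)cc1)(C(C)C)C(C)C
F4 | step 7 | triisopropyl{2,4,6-tris[4-(benzyloxy)benzyl]-3-{2-[3-(benzyloxy)phenyl]ethyl}-5-methoxyphenoxy}silane | COc1c(Cc2ccc(OCc3ccccc3)cc2)c(O[Si](C(C)C)(C(C)C)C(C)C)c(Cc2ccc(OCc3ccccc3)cc2)c(CCc2cccc(OCc3ccccc3)c2)c1Cc1ccc(OCc2ccccc2)cc1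
F5 | step 1 | tributyl(methoxyethynyl)stannane | CCCC[Sn](CCCC)(CCCC)C#COC
F6 | step 3 | lithium ethoxyacetylide | [Li]C#COCC
F7 | step 3 | 1-(benzyloxy)-4-(3-ethoxyprop-2-yn-1-yl)benzene | CCOC#CCc1ccc(OCc2ccccc2)cc1
F8 | step 3 | 2,4-bis[4-(benzyloxy)benzyl]-3-ethoxycyclobut-2-en-1-one (racemic) | CCOC1=C(Cc2ccc(OCc3ccccc3)cc2)C(=O)C1Cc1ccc(OCc2ccccc2)cc1
F9 | step 3 | 2,4-bis[4-(benzyloxy)benzyl]-1-{2-[3-(benzyloxy)phenyl]ethyl}-3-ethoxycyclobut-2-en-1-ol (mixture of diastereomers) | CCOC1=C(Cc2ccc(OCc3ccccc3)cc2)C(O)(CCc2cccc(OCc3ccccc3)c2)C1Cc1ccc(OCc2ccccc2)cc1
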